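## The problem

The target (20) consists of two meta-dioxygenated benzene rings joined through an unbranched fourteen-carbon chain, numbered here C1 (on ring A, a 3-hydroxy-5-methoxyphenyl group) to C14 (on ring B, a 3,5-dihydroxyphenyl group). The chain holds one E-disubstituted alkene, C8=C9, placed off-centre (seven methylenes towards ring A, five towards ring B), so the two arms are alike in polarity but not identical and no symmetric dimerisation can serve. There are no stereocentres; the alkene geometry is the only stereochemical element, nothing in the molecule can bias it, and so it must come from a stereospecific reaction and must not afterwards meet reagents that add reversibly to it. The fragile parts are the electron-rich rings (easily halogenated or oxidised) and the isolated alkene, which excludes hydrogenation, hydrogenolysis and free halogen. The single methyl ether has to be told apart from three free hydroxyls. The enabling feature lies in ring B, numbered as a resorcinol: the hydroxyl carbons C1 and C3 are 1,3-related across C2, the chain sits on C5, and both oxygens are free. Ring B is therefore a 5-alkylcyclohexane-1,3-dione less two hydrogens, and such a dione can be assembled from a methyl enone and a malonate by forming only the C5–C6 and C1–C2 bonds.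

## Retrosynthesis

The first step back from 20 is a functional-group addition. The hydrogen on C6 of ring B is replaced by a carboxyl group, which leads through acid 19 to the methyl resorcylate 18. In the forward sense a C–CO2 bond is broken. This carboxyl is the unavoidable remnant of the malonate, and 2,4-dihydroxybenzoic acids lose carbon dioxide on gentle warming. The forward reaction must hydrolyse a hindered ester and decarboxylate without touching C8=C9 or the ring A methyl ether.

Ring B of 18 is next taken out of the aromatic oxidation level, and the ring A hydroxyl is capped as a methoxymethyl ether. Two hydrogens are returned to the ring carbons that carry the ester and the chain, which gives the cyclohexane-1,3-dione ester 15. No skeletal bond is cut. The gain is that both ring B oxygens are now ketone oxygens that need neither protection nor differentiation, while ring A needs one protecting group only. The forward reaction must remove exactly two hydrogens from the dione ring in the presence of an isolated alkene and an activated aryl ether; this is the delicate point of the plan and is treated as such below.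

The dione ring of 15 is then cut at two bonds. One is the bond between the ester-bearing carbon and the chain-bearing carbon (C5–C6 of ring B). The other is the bond between the ring methylene flanked by the two ketones and the ketone carbon next to the ester-bearing carbon (C1–C2 of ring B). This gives the methyl enone 11 and dimethyl malonate 12. A cut at the aryl–chain bond of ring B would demand a second protected, pre-formed resorcinol and a second sp2–sp3 coupling. The cut chosen here removes a whole ring and leaves an acyclic dienone whose only functional handle is the enone. The forward reaction must add the malonate in conjugate fashion and then close one six-membered ring only.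

Enone 11 is cut at its C3=C4 double bond to the aldehyde 10, and 10 is traced to the primary alcohol 9. An olefination with a stabilised acetonyl ylide gives the E-enone reliably, and the enone geometry is in any case consumed in the annulation. The precursor is a simple ω-aryl alkenol, and the forward steps ask only for a mild oxidation that spares the alkene and the aryl ethers.

Alcohol 9 is cut at the bond between ring A and chain carbon C1, giving the aryl bromide 2 and the dienol 7; 2 is the methoxymethyl ether of commercial 1. Cutting at the ring brings ring A in with its oxygen pattern already differentiated and uses a terminal alkene as the latent nucleophile. A cut one bond further out (a benzylic olefination followed by reduction) would not be compatible with C8=C9. The forward reaction must hydroborate the terminal alkene of 7 selectively in the presence of the internal E-alkene and then couple at sp3 carbon.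

Dienol 7 is traced to the enynol 6 by converting the E-alkene into an alkyne. 6 is then cut at the bond between the alkyne carbon and the adjacent methylene on the ring A side (C7–C8 of the final chain), giving oct-7-yn-1-ol 3 and 7-bromohept-1-ene 4. The alkyne is the surest source of a pure E-alkene. The reduction is placed before ring A is attached, so that no arene or aryl ether is exposed to the dissolving metal. The carbinol carbon of 3 ends as C5 of ring B. The forward steps ask for C-alkylation of an alkynol dianion and a trans-selective reduction that leaves a terminal alkene alone.

## Roads not taken

Alternative 1: The chain is cut on both sides of the alkene, at C7–C8 and C9–C10, so that the two ring-bearing arms are stitched onto a two-carbon trans linchpin. In the forward sense (E)-1-bromo-2-iodoethene A2 would be coupled in one flask, first at the C–I bond with the ring A heptylzinc iodide A3 under PdCl2(DPEphos), then at the C–Br bond with the ring B pentylzinc iodide A4 under Pd(P(t-Bu)3)2. This would give the tris(methoxymethyl) ether A1, and acid would release 20. The merits are real. The route is highly convergent and its longest linear sequence is shorter than that of the plan proposed here. The alkene geometry is bought with A2 and carried through with retention. No oxidant or halogenating agent ever meets the alkene or the rings, and on this last point it is clearly the safer road. Its weak points are specific to this target. The two arms differ by two methylenes and one oxygen substituent, so any halogen scrambling or homocoupling gives symmetrical bis-ring A or bis-ring B alkenes that would be very hard to separate from A1. Each arm needs its own protection, chain attachment, iodide formation and zinc insertion, so the total number of operations is not lower. Ring B needs two protecting groups that the present plan does not use at all. Against the better convergence and the absence of a halogenation, the present plan sets a crossover-free assembly, an unprotected ring B and inexpensive reagents.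

Alternative 2: Ring A, not ring B, is disconnected, at the bond between its ester-bearing carbon and its chain-bearing carbon, leading to the open-chain 3,5,7-triketo ester A6. In the forward sense mild aqueous methanolic base would bring about an intramolecular aldol attack of C2 on the C7 ketone of A6 and dehydration, which closes ring A directly at the aromatic level as the resorcylate A5. The ester then shields its hydrogen-bonded ortho hydroxyl, so that methylation of the para hydroxyl would give A7. Hydrolysis, decarboxylation and removal of the ring B protecting groups would finish. Two merits stand out, and both are better than what the present plan offers. No dehydrogenation is needed, so no halogen comes near the alkene. The hydroxyl/methoxyl differentiation of ring A is solved by the molecule itself, without buying a differentiated ring A. The weak points are the supply and behaviour of A6. It has to be made by acylating a polyanion of a diketo ester with the whole lipophilic chain, which is seldom efficient. Such triketo esters also close competitively by Claisen attack or to pyranones, with an outcome that depends sharply on pH. Ring B must still be made separately with both hydroxyls protected. The present plan sets against this a ring-forming step with a single possible closure mode and a robust, easily made precursor, and it pays for that with the oxidation in step 8.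

Alternative 3: Ring A is cut into a four-carbon and a two-carbon piece, the 3-substituted cyclobutenone A9 and methoxyacetylene A10. Heating the two in toluene would open A9 to a vinylketene, which adds A10. Ring opening, six-electron electrocyclisation and tautomerisation would then give the phenol A8 with hydroxyl and methoxyl already differentiated and the ring A hydroxyl free. The merits are a neutral, thermal key step that is gentle to the alkene and direct access to the ring A pattern without any protecting group on ring A. In that respect it is more elegant than a purchased, protected ring A. The weak points are preparative. A9 would have to be built from a terminal alkyne by a ketene cycloaddition and dehalogenation, chemistry in which the chain alkene competes. A10 is volatile and not a shelf reagent. Ring B again needs two protecting groups and its own coupling. The step count would clearly exceed that of the present plan, which sets shorter length and commercial building blocks against the elegance of the ring A construction.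

Key step: step 7

Remark on the chemistry: compound 13 carries one stereocentre and compounds 14 to 16 carry two or three ring stereocentres. All form as racemic, epimerisable mixtures and are erased in step 8, so they are drawn without configuration. Alkoxides, phenoxides and carboxylates that merely accompany a step are treated as ionised forms of the numbered compound.

## Route

Step 1
Reactants: 1 3-bromo-5-methoxyphenol
Product: 2 1-bromo-3-methoxy-5-(methoxymethoxy)benzene
Conditions: MOMCl, i-Pr2NEt, CH2Cl2, 0 °C → rt
Reagents that add atoms: chloromethyl methyl ether, COCCl
Why: O-Alkylation of the phenol with a chloromethyl ether (acetal-type protection); the group is stable to the palladium coupling, the oxidation, the ylide and methoxide that follow and leaves under mild acid.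

Step 2
Reactants: 3 oct-7-yn-1-ol; 4 7-bromohept-1-ene
Product: 6 pentadec-14-en-7-yn-1-ol, via dilithium alkynide alkoxide 5 (not isolated)
Conditions: n-BuLi (2.1 equiv), THF/DMPU, −78 → 0 °C; then 4, 0 °C → rt; aq. NH4Cl
Reagents that add atoms: none
Why: Alkylation of an alkynol dianion: in THF/DMPU the acetylide carbon is far more nucleophilic than the lithium alkoxide, so the primary bromide is displaced at carbon (SN2) and the hydroxyl needs no protection.

Step 3
Reactants: 6 pentadec-14-en-7-yn-1-ol
Product: 7 (7E)-pentadeca-7,14-dien-1-ol
Conditions: Na, NH3(l)/THF, −33 °C; NH4Cl
Reagents that add atoms: none
Why: Dissolving-metal reduction of an internal alkyne; stepwise electron transfer and protonation pass through the more stable trans vinyl radical and anion, which fixes the E geometry of the later C8=C9 bond. The isolated terminal alkene is not reduced, and no arene is yet present that could suffer ring reduction or ether cleavage.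

Step 4
Reactants: 7 (7E)-pentadeca-7,14-dien-1-ol; 2 1-bromo-3-methoxy-5-(methoxymethoxy)benzene
Product: 9 (7E)-15-[3-methoxy-5-(methoxymethoxy)phenyl]pentadec-7-en-1-ol, via bis-boron adduct 8 (not isolated)
Conditions: 9-BBN (2.2 equiv), THF, 0 °C → rt; then aq. K3PO4, 2, PdCl2(dppf) (3 mol %), THF/DMF, 60 °C
Reagents that add atoms: none
Why: One equivalent of 9-BBN is taken up by the hydroxyl as a borinate and the second adds anti-Markovnikov to the monosubstituted alkene, which reacts far faster than the trans-disubstituted one. B-alkyl Suzuki–Miyaura coupling then joins the primary alkyl group to the aryl bromide, the wide bite angle of dppf favouring reductive elimination over β-hydride elimination, and the aqueous base frees the hydroxyl again.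

Step 5
Reactants: 9 (7E)-15-[3-methoxy-5-(methoxymethoxy)phenyl]pentadec-7-en-1-ol
Product: 10 (7E)-15-[3-methoxy-5-(methoxymethoxy)phenyl]pentadec-7-enal
Conditions: Dess–Martin periodinane, NaHCO3, CH2Cl2, 0 °C → rt
Reagents that add atoms: none
Why: Dess–Martin oxidation of a primary alcohol stops at the aldehyde and leaves the alkene and the electron-rich ring alone; the bicarbonate buffer keeps the acetic acid formed away from the acetal.

Step 6
Reactants: 10 (7E)-15-[3-methoxy-5-(methoxymethoxy)phenyl]pentadec-7-enal
Product: 11 (3E,10E)-18-[3-methoxy-5-(methoxymethoxy)phenyl]octadeca-3,10-dien-2-one
Conditions: Ph3P=CHC(O)CH3, toluene, 80 °C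
Reagents that add atoms: 1-(triphenyl-λ5-phosphanylidene)propan-2-one, CC(=O)C=P(c1ccccc1)(c1ccccc1)c1ccccc1
Why: Wittig olefination with a ketone-stabilised ylide, which reacts under thermodynamic control and should give the E-enone; the existing C10=C11 bond is not involved.

Step 7
Reactants: 11 (3E,10E)-18-[3-methoxy-5-(methoxymethoxy)phenyl]octadeca-3,10-dien-2-one; 12 dimethyl malonate
Product: 15 methyl 6-{(6E)-14-[3-methoxy-5-(methoxymethoxy)phenyl]tetradec-6-en-1-yl}-2,4-dioxocyclohexane-1-carboxylate (racemic and enolised), via open-chain Michael adduct 13 (not isolated), via sodium enolate 14 (not isolated)
Conditions: NaOMe (1.3 equiv), MeOH/THF, reflux; then cold 1 M HCl to pH 3–4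
Reagents that add atoms: none
Why: Methoxide deprotonates 12, and the soft malonate anion adds to C4 of enone 11 in a Michael addition, giving 13 and forming the bond that becomes C5–C6 of ring B. Under the same equilibrating conditions the enolate on the methyl side of the ketone attacks one ester carbonyl and expels methoxide (intramolecular Claisen condensation), forming the C1–C2 bond of ring B and closing the six-membered ring in a 6-(enolendo)-exo-trig mode. The closest known reaction type is the Michael–Claisen annulation of alk-3-en-2-ones with malonic esters, the standard entry to 5-alkylcyclohexane-1,3-diones. The ring product is at once deprotonated to the delocalised enolate 14, which makes the otherwise reversible sequence irreversible; brief cold acidification then gives 15 without loss of the acetal. Two stereocentres (C1 and C6 of 15) arise without control as a racemic, epimerisable mixture in which the trans arrangement should prevail, and both are erased in step 8. Conjugate addition over carbonyl addition is secured by the stabilised nucleophile and the reversibility of 1,2-addition. A single ring size is secured because the enolate on the methylene side could close only a four-membered ring. The unactivated C10=C11 alkene and both ethers are inert to methoxide.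

Step 8
Reactants: 15 methyl 6-{(6E)-14-[3-methoxy-5-(methoxymethoxy)phenyl]tetradec-6-en-1-yl}-2,4-dioxocyclohexane-1-carboxylate
Product: 18 methyl 2,4-dihydroxy-6-[(6E)-14-(3-hydroxy-5-methoxyphenyl)tetradec-6-en-1-yl]benzoate, via 3-bromo dione 16 (not isolated), via MOM-protected resorcylate 17 (not isolated)
Conditions: NBS (1.0 equiv), THF, −20 °C, dark; then DMF, 70 °C; then MeOH, 50 °C
Reagents that add atoms: none
Why: Halogenation–dehydrohalogenation aromatisation of a 2,4-dioxocyclohexanecarboxylate: NBS transfers one bromine to the enol carbon between the two ring carbonyls of 15 much faster than it can attack the isolated alkene or ring A in the cold and dark, and succinimide takes up the proton, so no acid is set free at this stage. On warming in DMF, 16 loses HBr (by 1,4-elimination through its dienol, or by 1,2-elimination after migration of bromine to the ester-bearing carbon) and tautomerises to resorcylate 17 with all ring stereocentres gone. The HBr set free then exchanges the methoxymethyl group into methanol as dimethoxymethane, giving 18.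

Step 9
Reactants: 18 methyl 2,4-dihydroxy-6-[(6E)-14-(3-hydroxy-5-methoxyphenyl)tetradec-6-en-1-yl]benzoate
Product: 20 5-[(6E)-14-(3-hydroxy-5-methoxyphenyl)tetradec-6-en-1-yl]benzene-1,3-diol, via resorcylic acid 19 (not isolated)
Conditions: NaOH (2 M aq.), MeOH, reflux, N2; then HCl to pH 2, 60 °C
Reagents that add atoms: none
Why: Saponification of the resorcylate ester, followed by protodecarboxylation of the 2,4-dihydroxybenzoic acid, which is easy because ring protonation at the carboxyl-bearing carbon is assisted by the ortho and para hydroxyls. The isolated E-alkene and the aryl methyl ether are inert to aqueous base and to dilute acid at this temperature.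

## Compound list

1 | 3-bromo-5-methoxyphenol | COc1cc(O)cc(Br)c1 | starting material
2 | 1-bromo-3-methoxy-5-(methoxymethoxy)benzene | COCOc1cc(OC)cc(Br)c1 | intermediate
3 | oct-7-yn-1-ol | C#CCCCCCCO | starting material
4 | 7-bromohept-1-ene | C=CCCCCCBr | starting material
5 | dilithium salt of oct-7-yn-1-ol (lithium 8-lithiooct-7-yn-1-olate) | [Li+].[Li+].[O-]CCCCCCC#[C-] | intermediate (not isolated)
6 | pentadec-14-en-7-yn-1-ol | OCCCCCCC#CCCCCCC=C | intermediate
7 | (7E)-pentadeca-7,14-dien-1-ol | OCCCCCC/C=C/CCCCCC=C | intermediate
8 | 9-[(8E)-15-(9-borabicyclo[3.3.1]nonan-9-yloxy)pentadec-8-en-1-yl]-9-borabicyclo[3.3.1]nonane | C1CCC2CCCC1B2CCCCCCC/C=C/CCCCCCOB1C2CCCC1CCC2 | intermediate (not isolated)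
9 | (7E)-15-[3-methoxy-5-(methoxymethoxy)phenyl]pentadec-7-en-1-ol | OCCCCCC/C=C/CCCCCCCc1cc(OC)cc(OCOC)c1 | intermediate
10 | (7E)-15-[3-methoxy-5-(methoxymethoxy)phenyl]pentadec-7-enal | O=CCCCCC/C=C/CCCCCCCc1cc(OC)cc(OCOC)c1 | intermediate
11 | (3E,10E)-18-[3-methoxy-5-(methoxymethoxy)phenyl]octadeca-3,10-dien-2-one | CC(=O)/C=C/CCCCC/C=C/CCCCCCCc1cc(OC)cc(OCOC)c1 | intermediate
12 | dimethyl malonate | COC(=O)CC(=O)OC | starting material
13 | dimethyl 2-{(10E)-18-[3-methoxy-5-(methoxymethoxy)phenyl]-2-oxooctadec-10-en-4-yl}propanedioate (racemic) | COC(=O)C(C(=O)OC)C(CC(C)=O)CCCCC/C=C/CCCCCCCc1cc(OC)cc(OCOC)c1 | intermediate (not isolated)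
14 | sodium 4-(methoxycarbonyl)-5-{(6E)-14-[3-methoxy-5-(methoxymethoxy)phenyl]tetradec-6-en-1-yl}-3-oxocyclohex-1-en-1-olate (racemic) | [Na+].[O-]C1=CC(=O)C(C(=O)OC)C(CCCCC/C=C/CCCCCCCc2cc(OC)cc(OCOC)c2)C1 | intermediate (not isolated)
15 | methyl 6-{(6E)-14-[3-methoxy-5-(methoxymethoxy)phenyl]tetradec-6-en-1-yl}-2,4-dioxocyclohexane-1-carboxylate (racemic; drawn as the triketo form, present mainly as the 2-hydroxy-4-oxocyclohex-2-ene enol) | COC(=O)C1C(=O)CC(=O)CC1CCCCC/C=C/CCCCCCCc1cc(OC)cc(OCOC)c1 | intermediate
16 | methyl 3-bromo-6-{(6E)-14-[3-methoxy-5-(methoxymethoxy)phenyl]tetradec-6-en-1-yl}-2,4-dioxocyclohexane-1-carboxylate (racemic mixture of diastereomers) | COC(=O)C1C(=O)C(Br)C(=O)CC1CCCCC/C=C/CCCCCCCc1cc(OC)cc(OCOC)c1 | intermediate (not isolated)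
17 | methyl 2,4-dihydroxy-6-{(6E)-14-[3-methoxy-5-(methoxymethoxy)phenyl]tetradec-6-en-1-yl}benzoate | COC(=O)c1c(O)cc(O)cc1CCCCC/C=C/CCCCCCCc1cc(OC)cc(OCOC)c1 | intermediate (not isolated)
18 | methyl 2,4-dihydroxy-6-[(6E)-14-(3-hydroxy-5-methoxyphenyl)tetradec-6-en-1-yl]benzoate | COC(=O)c1c(O)cc(O)cc1CCCCC/C=C/CCCCCCCc1cc(O)cc(OC)c1 | intermediate
19 | 2,4-dihydroxy-6-[(6E)-14-(3-hydroxy-5-methoxyphenyl)tetradec-6-en-1-yl]benzoic acid | OC(=O)c1c(O)cc(O)cc1CCCCC/C=C/CCCCCCCc1cc(O)cc(OC)c1 | intermediate (not isolated)
20 | 5-[(6E)-14-(3-hydroxy-5-methoxyphenyl)tetradec-6-en-1-yl]benzene-1,3-diol | COc1cc(O)cc(CCCCCCC/C=C/CCCCCc2cc(O)cc(O)c2)c1 | target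

## Step count

Total step count: 9. Longest linear sequence: 8 steps (steps 2 to 9, from 3 to 20); step 1 is a one-step branch that joins at step 4.

## Least certain steps

Step 8. The most likely failure is leakage of electrophilic bromine. NBS may attack the activated ring A in competition with the enol. While 16 is being converted into 17, the bromo dione is itself a bromine donor; with the HBr being released it can revert to the dione and free bromine. This bromine could substitute ring A or the newly formed resorcinol ring, or add to the C=C bond, and bromine atoms could equilibrate the alkene geometry. Release of the methoxymethyl cation in hot acidic DMF before methanol is present could alkylate a phenolic ring. The fallback avoids halogen and acid altogether and sets out from 15. Two equivalents of LDA in THF at −78 °C would form the dianion, whose second, more reactive site is the carbon flanked by ester and ketone. PhSeBr would give the selenide methyl 6-{(6E)-14-[3-methoxy-5-(methoxymethoxy)phenyl]tetradec-6-en-1-yl}-2,4-dioxo-1-(phenylselanyl)cyclohexane-1-carboxylate F1. Oxidation with NaIO4 in buffered aqueous methanol would give the selenoxide, which eliminates syn towards the chain-bearing carbon and tautomerises to 17. Catalytic HCl in methanol would then remove the acetal, and the route is rejoined at 18.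

Step 7 (key step). The most likely failure is incomplete ring closure together with loss of enone by base-induced side reactions. These are migration of the C3=C4 bond out of conjugation after γ-deprotonation, reversible addition of methoxide, and self-condensation. The long lipophilic substrate is expected to react more slowly in methanol than short-chain enones, which gives these processes time. The fallback forms the same two ring bonds in a different order and sets out from aldehyde 10. Knoevenagel condensation with 12 (piperidine, AcOH, toluene, water separator) would give dimethyl 2-{(7E)-15-[3-methoxy-5-(methoxymethoxy)phenyl]pentadec-7-en-1-ylidene}propanedioate F2. Conjugate addition of the lithium enolate of acetone (LDA, acetone, THF, −78 °C) to this doubly activated acceptor would give, after protonation, the open-chain adduct 13, where the route is rejoined. NaOMe in methanol then only has to perform the Claisen closure to 14 and 15.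

Step 4. The most likely failure is imprecise hydroboration. The hydroxyl consumes 9-BBN at a rate not far from that of the alkene, so either some terminal alkene is left or surplus borane begins to add to the internal alkene. Unquenched B–H could also reduce the aryl bromide at zerovalent palladium. The fallback changes the order of assembly and sets out from 4 and 2. Hydroboration of 4, which has neither a hydroxyl nor a second alkene, and the same coupling would give 1-(7-bromoheptyl)-3-methoxy-5-(methoxymethoxy)benzene F3; a primary alkyl bromide is not expected to undergo oxidative addition with this catalyst. The dianion of 3, made as in step 2, would be alkylated with F3 to give 15-[3-methoxy-5-(methoxymethoxy)phenyl]pentadec-7-yn-1-ol F4. Reduction with Na in NH3/THF without an added proton donor, so that the arene is spared, rejoins the route at 9. The price is that the dissolving-metal step then has to tolerate ring A.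

Step 9. The most likely failure is sluggish acyl attack on an ester flanked by the alkyl chain and an ionised ortho hydroxyl. Long heating would then be needed, during which the electron-rich phenoxides can be oxidised by adventitious air. The fallback cleaves the ester at the methyl carbon instead of the acyl carbon and sets out from 18. NaSEt in DMF at 80 °C would demethylate the ester by SN2 attack; the ring A aryl methyl ether needs far higher temperatures for the same cleavage. Acidification and gentle warming then decarboxylate 19, and the route is rejoined at 20. This fallback passes through no compound outside the list (F0).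

Further compounds
F1 | step 8 | methyl 6-{(6E)-14-[3-methoxy-5-(methoxymethoxy)phenyl]tetradec-6-en-1-yl}-2,4-dioxo-1-(phenylselanyl)cyclohexane-1-carboxylate | COC(=O)C1([Se]c2ccccc2)C(=O)CC(=O)CC1CCCCC/C=C/CCCCCCCc1cc(OC)cc(OCOC)c1
F2 | step 7 | dimethyl 2-{(7E)-15-[3-methoxy-5-(methoxymethoxy)phenyl]pentadec-7-en-1-ylidene}propanedioate | COC(=O)C(=CCCCCC/C=C/CCCCCCCc1cc(OC)cc(OCOC)c1)C(=O)OC
F3 | step 4 | 1-(7-bromoheptyl)-3-methoxy-5-(methoxymethoxy)benzene | COCOc1cc(OC)cc(CCCCCCCBr)c1
F4 | step 4 | 15-[3-methoxy-5-(methoxymethoxy)phenyl]pentadec-7-yn-1-ol | OCCCCCCC#CCCCCCCCc1cc(OC)cc(OCOC)c1
F0 | step 9 | none | none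
A1 | alternative 1 | 1-{(8E)-14-[3,5-bis(methoxymethoxy)phenyl]tetradec-8-en-1-yl}-3-methoxy-5-(methoxymethoxy)benzene | COCOc1cc(OC)cc(CCCCCCC/C=C/CCCCCc2cc(OCOC)cc(OCOC)c2)c1
A2 | alternative 1 | (E)-1-bromo-2-iodoethene | Br/C=C/I
A3 | alternative 1 | {7-[3-methoxy-5-(methoxymethoxy)phenyl]heptyl}zinc iodide | COCOc1cc(OC)cc(CCCCCCC[Zn]I)c1
A4 | alternative 1 | {5-[3,5-bis(methoxymethoxy)phenyl]pentyl}zinc iodide | COCOc1cc(OCOC)cc(CCCCC[Zn]I)c1
A5 | alternative 2 | methyl 2-{(8E)-14-[3,5-bis(methoxymethoxy)phenyl]tetradec-8-en-1-yl}-4,6-dihydroxybenzoate | COC(=O)c1c(O)cc(O)cc1CCCCCCC/C=C/CCCCCc1cc(OCOC)cc(OCOC)c1
A6 | alternative 2 | methyl (15E)-21-[3,5-bis(methoxymethoxy)phenyl]-3,5,7-trioxohenicos-15-enoate | COC(=O)CC(=O)CC(=O)CC(=O)CCCCCCC/C=C/CCCCCc1cc(OCOC)cc(OCOC)c1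
A7 | alternative 2 | methyl 2-{(8E)-14-[3,5-bis(methoxymethoxy)phenyl]tetradec-8-en-1-yl}-6-hydroxy-4-methoxybenzoate | COC(=O)c1c(O)cc(OC)cc1CCCCCCC/C=C/CCCCCc1cc(OCOC)cc(OCOC)c1
A8 | alternative 3 | 3-{(8E)-14-[3,5-bis(methoxymethoxy)phenyl]tetradec-8-en-1-yl}-5-methoxyphenol | COc1cc(O)cc(CCCCCCC/C=C/CCCCCc2cc(OCOC)cc(OCOC)c2)c1
A9 | alternative 3 | 3-{(8E)-14-[3,5-bis(methoxymethoxy)phenyl]tetradec-8-en-1-yl}cyclobut-2-en-1-one | O=C1C=C(CCCCCCC/C=C/CCCCCc2cc(OCOC)cc(OCOC)c2)C1
A10 | alternative 3 | methoxyacetylene (methoxyethyne) | COC#C
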